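0.428 min⁻¹ was the first number I took from the earlier runs: it is the first-order rate constant at which the summed target of violet, grey and amber fell between 1.33 min and 5.00 min, the chance per minute that a molecule of target becomes over-reaction product.

| setting | violet | grey | amber | flask |
|---|---|---|---|---|
| starting material | 0.10 M | 0.15 M | 0.20 M | 0.20 M |
| enzyme | 20 µM | 20 µM | 30 µM | 20 µM |
| remark | run made earlier | run made earlier | run made earlier |  |
| time |  |  |  | 25 min |

| run | time / min | target / % |
|---|---|---|
| violet | 0.250 | 66 |
| violet | 1.33 | 57 |
| violet | 5.00 | 12 |
| violet | 25.0 | 0 |
| grey | 0.250 | 58 |
| grey | 1.33 | 59 |
| grey | 5.00 | 11 |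
| grey | 25.0 | 1 |
| amber | 0.250 | 74 |
| amber | 1.33 | 57 |
| amber | 5.00 | 13 |
| amber | 25.0 | 0 |

(each reading ± 1.5 percentage points)

- on the list of suspects stand: starting material + enzyme <-> complex; complex -> enzyme + target; target -> over-reaction product

- time, not beyond 25 min, at which the flask holds most target
- the amount of target, in percent of the starting material charged, at that time

I followed one molecule through the flask. It waits as starting material until the enzyme converts it, and then lives as target for a mean life of 2.34 min. The amber run has the flask's 0.20 M of starting material, so I read the wait there, though it holds more enzyme than the flask. Its 74% at 0.250 min had been target for about 0.125 min on average, so about 78.1% of the charge had been converted. Treating the pool as emptying with one constant chance per minute, which is crude, gives a mean wait of 0.165 min. Enzyme stood far below the starting material, so at this fixed starting material I took the wait as inverse to enzyme, and the flask's 20 µM against amber's 30 µM gives an estimated wait of 0.247 min.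

The wait divided by the life, which I call the fork odds (a selectivity factor for two steps in sequence), is 0.106. For two first-order steps, target peaks where making has fallen to loss. My reckoning put that at 0.621 min, holding 76.7%. The forecast gave 0.62 min (0.45 min to 0.85 min) and 80% (75% to 85%), holding that “the maximum comes when formation equals decay”; my time matched it, and my amount stood 3.3 percentage points lower.

The flask reached its best at 0.620 min with 79.5% target, and by then 15.4% of the charge was over-reaction product.

    starting material + enzyme ⇌ complex (K = 11.0 L mol⁻¹, k = 50000 L mol⁻¹ s⁻¹)
    complex → enzyme + target (k = 670 s⁻¹)
    target → over-reaction product (k = 0.00760 s⁻¹)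

For a neighbour flask, charged like this one but with 8.0 × 10⁻⁶ M of enzyme, I scaled the same amber wait to its enzyme, which gives estimated fork odds of 0.264 and a peak of 62.0%. That neighbour's best was 63.8%.

The numbers in the tables were generated by integration on assumed constants, and the scatter is random.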